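The question was how far the electrophile gets by 10 min, when the readings stop at 5.00 min.

| setting | gamma | eta | Sunday's | Thursday's |
|---|---|---|---|---|
| electrophile | 0.40 M | 0.40 M | 0.40 M | 0.40 M |
| nucleophile | 1 equiv | 1 equiv | 1.00 equiv | 1.00 equiv |
| free base | 2.4 equiv | 4.7 equiv | 2.00 equiv | 4.00 equiv |
| scavenger | 1 equiv | 1 equiv | 1.00 equiv | 1.00 equiv |
| remark | run made earlier | run made earlier |  |  |
| time |  |  | 10 min | 10 min |

| run | time / min | electrophile / % | product / % |
|---|---|---|---|
| gamma | 0.667 | 38.2 | 56.4 |
| gamma | 1.33 | 33.0 | 63.6 |
| gamma | 2.00 | 25.1 | 68.8 |
| gamma | 3.00 | 18.7 | 77.0 |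
| gamma | 4.00 | 16.7 | 81.0 |
| gamma | 5.00 | 12.3 | 87.9 |
| eta | 0.250 | 52.1 | 43.0 |
| eta | 0.833 | 35.9 | 58.1 |
| eta | 1.33 | 28.3 | 63.8 |
| eta | 2.00 | 25.6 | 70.1 |
| eta | 3.00 | 18.4 | 82.1 |
| eta | 4.00 | 13.2 | 83.7 |
| eta | 5.00 | 11.2 | 88.2 |

(scatter of a reading: 1 percentage point)

- a reading or a percentage of product counts all its forms, free or not

1. part of the electrophile that has reacted at the end, Sunday's
2. part of the electrophile that has reacted at the end, Thursday's
3. what raising the equivalents of free base from its lowest to its highest value here does to the part of the electrophile that has reacted (changes below 5 percentage points count as none) (it falls / no change / it rises)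

Electrophile and nucleophile were charged equally, so I expected a second-order tail: the reciprocal of f, the fraction of electrophile left, should climb on a straight line. The early fall was steeper, so I read the line from 2.00 min on. It gave 1.38 min⁻¹ in gamma and 1.67 min⁻¹ in eta. I carried their mean, 1.53 min⁻¹, as s, the rise of the reciprocal of f per minute. Starting from the mean reciprocal at the last reading, 8.53, the line left 6.18% at 10 min.

My second way was a first-order tail. The same readings gave a constant of 0.257 min⁻¹, and from 11.7% that left 3.25%, less than the line. The tail was the one that cheated, because its constant was read while f stood higher than it does after the last reading, and on second-order terms the constant is s times f. So I put the mean f of the tail back in and went round again: 6.62%, then 5.82%, closing on the line from both sides.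

Run by run, the line gave 93.4% reacted for gamma and 94.2% for eta, a gap smaller than 5 percentage points. I committed to 93.8% reacted in both flasks and no change, though Sunday's base lies a little below gamma's.

The forecast gave 94.5% for Sunday's and 94.5% for Thursday's, with no change, holding that “base has essentially no effect on the rate in this range”.

The flasks gave 94.7% for Sunday's and 95.8% for Thursday's, a change of 1.1 points, so no change.

    acid set free + free base ⇌ salt of the base (K = 1400 M⁻¹, k = 0.0380 M⁻¹ s⁻¹)
    crystals ⇌ product, rate k2*(cs2 - [product]) while solid is left; crystals form when [product] > cs2 (solubility = 28.0 mM, k = 0.870 s⁻¹)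
    electrophile + nucleophile → acid set free + product (k = 0.210 M⁻¹ s⁻¹)
    acid set free + scavenger → scavenged by-product (k = 0.260 M⁻¹ s⁻¹)
    electrophile + acid set free ⇌ idle adduct, settled at all times (K = 15.0 M⁻¹)
    nucleophile + acid set free ⇌ protonated nucleophile, settled at all times (K = 320 M⁻¹)

In Sunday's flask the reciprocal of f climbed at 2.27 min⁻¹ from 5.00 min to 10.0 min, faster than s. There the half-life of electrophile by its step with nucleophile was 0.14 min as charged but 0.90 min at 0.351 min.

For a neighbour of Sunday's flask charged with 4.00 equiv of nucleophile, I multiplied s by the charged excess, 3.00 times the electrophile, which gave as an estimate a pseudo-first-order tail with time constant 0.218 min, short against 10 min. That neighbour reached 100%, with 0% electrophile left.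

The runs were computed from invented constants; noise was put on by code.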